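Starting material is what you count first, since its readings ask for no theory of where it goes.

in all of them: starting material 0.050 M

|  | reagent in the second phase | protic impurity | remark | time | volume of the second phase over the first |
|---|---|---|---|---|---|
| violet | 0.050 M | 1.7 mM | run made earlier |  |  |
| green | 0.050 M | 3.8 mM | run made earlier |  |  |
| blue | 0.10 M | 2.5 mM | run made earlier |  |  |
| flask | 0.0500 M | 2.50 mM |  | 30 min | 2.0 |

| run | time / min | target / % | starting material / % |
|---|---|---|---|
| violet | 1.33 | 2.5 | 97.0 |
| violet | 4.00 | 6.5 | 90.4 |
| violet | 6.00 | 8.6 | 85.4 |
| violet | 10.0 | 9.3 | 79.4 |
| violet | 15.0 | 11.2 | 71.6 |
| violet | 20.0 | 10.9 | 66.3 |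
| green | 1.33 | 2.1 | 97.1 |
| green | 2.50 | 5.1 | 93.9 |
| green | 4.00 | 7.5 | 89.5 |
| green | 6.00 | 7.5 | 87.2 |
| green | 10.0 | 10.3 | 79.9 |
| green | 20.0 | 10.8 | 66.3 |
| blue | 1.50 | 7.2 | 92.7 |
| blue | 5.00 | 14.1 | 77.5 |
| blue | 8.00 | 16.1 | 67.7 |
| blue | 12.0 | 17.9 | 57.2 |
| blue | 20.0 | 19.7 | 42.8 |

(standard deviation of a reading: 0.5 percentage points)

- target is meant together with its product in the second phase
- in the second phase: reagent in the second phase, product in the second phase; everything else is in the first
- charges count per volume of the first phase; a concentration in a rate is the amount of a species over the volume of its own phase; every rate counts per litre of the first phase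
- the earlier runs hold the two phases in the same ratio of volumes as the flask asked about

- how much target and product in the second phase together there is at 30 min, in percent of the starting material charged
- part of the starting material charged that has reacted at 30 min

Take the main step by itself. The flask has the violet run's charges of starting material and reagent in the second phase, and these are equal, so I try a second-order law with equal partners: what was charged over what is left, minus one, grows in proportion to time. The violet run gives 0.0254 min⁻¹ from its last reading and 0.0259 min⁻¹ from the reading at 10.0 min, so at 30 min I reckon 43.3% reacted in the flask. With this step by itself, target equals what has reacted.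

Now add the protic impurity. Violet holds 1.7 mM and green 3.8 mM, yet at 20.0 min starting material reads 66.3% and 66.3%, and target 10.9% and 10.8%. The flask's charge lies between them, so my number stays where it is.

Then add the loss of target. In the violet run target stands at 11.2% and 10.9% while starting material keeps falling. So define the holding time: the elapsed time multiplied by target present over starting material reacted. Violet gives 6.47 min. Blue, with twice the reagent, gives 6.89 min, so the reading moves little between these two runs. This is the crossing as I read it: in violet the elapsed time has passed the holding time, and target stands nearly still while starting material goes on reacting. For the flask I take reacted times holding time over time, which gives 9.33%.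

The forecast gives 8.8% and 43.5% reacted, on its own grounds: “Treating the loss as first order in target”.

The flask gives 12.4% of target with product in the second phase, and 42.7% reacted.

    reagent in the reaction phase + protic impurity → quenched reagent (k = 21.9 M⁻¹ min⁻¹)
    reagent in the reaction phase ⇌ reagent in the second phase, rate k2*([reagent in the reaction phase] - [reagent in the second phase]/K2) per volume of the first phase (partition coefficient = 0.756, kL = 6.07 min⁻¹)
    starting material + reagent in the reaction phase → target (k = 1.55 M⁻¹ min⁻¹)
    target → decomposed product (k = 0.210 min⁻¹)
    reagent in the reaction phase ⇌ dormant form (K = 0.417, k = 0.107 min⁻¹)
    target ⇌ product in the second phase, rate k6*([target] - [product in the second phase]/K6) per volume of the first phase (partition coefficient = 8.43, kL = 0.0670 min⁻¹)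

Put the result back and the flask's holding time at 30 min is 8.70 min, longer than violet's reading at 20.0 min, and at 30.0 min the flask has 9.08% as product in the second phase. The yield stays this low because decomposition in the reaction phase competes with slow uptake into the second phase: without decomposition the flask gives 42.7%, and with fast uptake 34.4%. In the same flask read at 80 min, the holding time reaches 17.8 min, with 13.3% in the second phase out of 14.6%.

Readings and results stem from a simulated flask from invented constants; scatter was added.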